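**Retrosynthetic overview**
1. Target 12 ⇐ triol dibenzoate 10, by mono-acetylation of the only cis-diol through a cyclic orthoacetate that opens to the axial acetate.
2. 10 ⇐ dihydroxy enoate 6, by silylation of the unhindered allylic OH, ester reduction, double benzoylation and global deprotection.
3. 6 ⇐ meso bis-epoxy cycloheptanone 4, by a methoxide-triggered 1,2-shift of a ring C–C bond (semibenzilic 7→6 ring contraction, catalyst-controlled desymmetrisation) followed by E1cB opening of the second oxirane.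
4. 4 ⇐ tropone 1, by cis-dihydroxylation of C4=C5, acetonide formation and double nucleophilic epoxidation.
5. Ring order: the seven-membered carbocycle is bought; the dioxolane (step 2) and two oxiranes (step 3) are temporary; the cyclohexene ring is formed in step 4.

Assumption: tropone is the commercial starting material; acylating, silylating and acetal-forming agents are treated as reagents; the ProPhenol antipode that leads to 6 is fixed in a first screen.

**Step 1**
Reactants: 1 tropone (cyclohepta-2,4,6-trien-1-one)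
Product: 2 (4R,5S)-4,5-dihydroxycyclohepta-2,6-dien-1-one (meso cis-diol)
Conditions: OsO4 (2 mol%), NMO (1.1 equiv), acetone–H2O 4:1, 0 °C
Reagents that add atoms: N-methylmorpholine N-oxide (C[N+]1([O-])CCOCC1); water (O)
Why: Upjohn syn-dihydroxylation: electrophilic OsO4 takes the γ,δ-alkene C4=C5 (the only C=C not directly conjugated to the carbonyl, as in dienone and dienoate dihydroxylations) and its suprafacial [3+2] addition sets the two hydroxyls cis, giving the meso diol.

**Step 2**
Reactants: 2 (4R,5S)-4,5-dihydroxycyclohepta-2,6-dien-1-one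
Product: 3 (3aR,8aS)-2,2-dimethyl-3a,8a-dihydro-6H-cyclohepta[d][1,3]dioxol-6-one (meso)
Conditions: Me2C(OMe)2, PPTS (cat.), acetone, rt
Reagents that add atoms: 2,2-dimethoxypropane (COC(C)(C)OC)
Why: Acid-catalysed acetonide formation (transketalisation) on the cis-diol; no stereocentre is touched, and the dioxolane prevents dehydration to 4-hydroxytropone and shields one ring face for step 3.

**Step 3**
Reactants: 3 (3aR,8aS)-2,2-dimethyl-3a,8a-dihydro-6H-cyclohepta[d][1,3]dioxol-6-one
Product: 4 meso 4,5:7,8-diepoxy-2,2-dimethylhexahydro-6H-cyclohepta[d][1,3]dioxol-6-one (both oxirane oxygens on the ring face opposite to the dioxolane oxygens)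
Conditions: t-BuOOH (3 equiv, in decane), DBU (0.3 equiv), CH2Cl2, 0 °C
Reagents that add atoms: tert-butyl hydroperoxide (CC(C)(C)OO)
Why: Double Weitz–Scheffer nucleophilic epoxidation of the cross-conjugated dienone: each t-BuOO– adds to a β-carbon anti to the adjacent dioxolane C–O bond and the enolate closes the oxirane, so both epoxides are trans to the acetonide and cis to each other (meso).

**Step 4**
Reactants: 4 meso 4,5:7,8-diepoxy-2,2-dimethylhexahydro-6H-cyclohepta[d][1,3]dioxol-6-one
Product: 6 methyl (3aR,4S,7R,7aS)-4,7-dihydroxy-2,2-dimethyl-3a,4,7,7a-tetrahydro-1,3-benzodioxole-5-carboxylate, via epoxy hydroxy ester 5 (not isolated)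
Conditions: ProPhenol ligand (10 mol%), Et2Zn (20 mol%), MeOH (5 equiv), 4 Å MS, THF, 0 °C → rt; then DBU (0.5 equiv), rt
Reagents that add atoms: methanol (CO)
Why: Proposed new method: catalytic enantioselective desymmetrising semibenzilic (quasi-Favorskii) ring contraction – zinc methoxide adds to the ketone anti to the oxiranes, the zinc hemiketalate lies syn to both epoxide oxygens, the second zinc of the chiral dinuclear catalyst activates one of the two enantiotopic oxiranes, and the antiperiplanar ring C–C bond makes a 1,2-shift to that α-carbon (inversion there, β-C–O retained; no α-H, so no cyclopropanone path), which contracts the seven- to the six-membered ring and turns the hemiketal carbon into the exocyclic CO2Me; DBU then opens the remaining β,γ-epoxide by E1cB to give the ring alkene and the second allylic OH, so both carbinols end trans to the acetonide and the absolute sense comes from the catalyst; closest known chemistry is the base-induced Favorskii-type ring contraction of α,β-epoxy ketones and dinuclear-zinc or (salen)metal desymmetrisation of meso substrates.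

**Step 5**
Reactants: 6 methyl (3aR,4S,7R,7aS)-4,7-dihydroxy-2,2-dimethyl-3a,4,7,7a-tetrahydro-1,3-benzodioxole-5-carboxylate
Product: 7 methyl (3aR,4S,7R,7aR)-4-hydroxy-2,2-dimethyl-7-[(triethylsilyl)oxy]-3a,4,7,7a-tetrahydro-1,3-benzodioxole-5-carboxylate
Conditions: TESCl (1.05 equiv), imidazole, CH2Cl2, –40 °C
Reagents that add atoms: chlorotriethylsilane (CC[Si](Cl)(CC)CC)
Why: Chemoselective silylation: the 7-OH is an unhindered allylic alcohol next to the vinylic CH, whereas the 4-OH is flanked by the ester-bearing alkene carbon and hydrogen-bonded to the ester, so TESCl at low temperature protects only O-7 (no stereocentre affected).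

**Step 6**
Reactants: 7 methyl (3aR,4S,7R,7aR)-4-hydroxy-2,2-dimethyl-7-[(triethylsilyl)oxy]-3a,4,7,7a-tetrahydro-1,3-benzodioxole-5-carboxylate
Product: 8 (3aR,4S,7R,7aR)-5-(hydroxymethyl)-2,2-dimethyl-7-[(triethylsilyl)oxy]-3a,4,7,7a-tetrahydro-1,3-benzodioxol-4-ol
Conditions: DIBAL-H (3.5 equiv), CH2Cl2, –78 °C; Rochelle salt work-up
Reagents that add atoms: none
Why: DIBAL-H 1,2-reduction of the α,β-unsaturated methyl ester to the primary allylic alcohol; silyl ether, acetonide and the trisubstituted alkene are inert at –78 °C.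

**Step 7**
Reactants: 8 (3aR,4S,7R,7aR)-5-(hydroxymethyl)-2,2-dimethyl-7-[(triethylsilyl)oxy]-3a,4,7,7a-tetrahydro-1,3-benzodioxol-4-ol
Product: 9 [(3aR,4S,7R,7aR)-4-(benzoyloxy)-2,2-dimethyl-7-[(triethylsilyl)oxy]-3a,4,7,7a-tetrahydro-1,3-benzodioxol-5-yl]methyl benzoate
Conditions: BzCl (2.5 equiv), pyridine, DMAP (cat.), CH2Cl2, 0 °C → rt
Reagents that add atoms: benzoyl chloride (O=C(Cl)c1ccccc1)
Why: DMAP-catalysed O-acylation (nucleophilic catalysis) of the primary and the secondary allylic hydroxyl installs both benzoates with retention at C4.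

**Step 8**
Reactants: 9 [(3aR,4S,7R,7aR)-4-(benzoyloxy)-2,2-dimethyl-7-[(triethylsilyl)oxy]-3a,4,7,7a-tetrahydro-1,3-benzodioxol-5-yl]methyl benzoate
Product: 10 [(3R,4S,5S,6S)-6-(benzoyloxy)-3,4,5-trihydroxycyclohex-1-en-1-yl]methyl benzoate
Conditions: TFA–H2O 9:1, CH2Cl2, 0 °C
Reagents that add atoms: none
Why: Aqueous acid hydrolysis cleaves the isopropylidene acetal and the triethylsilyl ether while the benzoates survive; low temperature limits acyl migration and no stereocentre is involved.

**Step 9**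
Reactants: 10 [(3R,4S,5S,6S)-6-(benzoyloxy)-3,4,5-trihydroxycyclohex-1-en-1-yl]methyl benzoate
Product: 12 [(3R,4S,5S,6S)-5-(acetyloxy)-6-(benzoyloxy)-3,4-dihydroxycyclohex-1-en-1-yl]methyl benzoate, via cyclic orthoacetate 11 (not isolated)
Conditions: MeC(OMe)3 (1.5 equiv), CSA (cat.), MeCN, rt; then 80% aq. AcOH, rt
Reagents that add atoms: trimethyl orthoacetate (COC(C)(OC)OC); water (O)
Why: Cyclic orthoester formation on the only cis-diol (O-4/O-5) and mild acid hydrolysis via the dioxolan-2-ylium/hemiorthoester, which opens under stereoelectronic control to the axial acetate and equatorial alcohol (orthoester rule of carbohydrate chemistry); in the half-chair that keeps the 6-OBz pseudo-axial (A1,2 strain with CH2OBz) O-5 is axial, so the acetate lands on O-5 and no stereocentre changes.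

**Compound list**
1 | tropone (cyclohepta-2,4,6-trien-1-one) | O=C1C=CC=CC=C1 | starting material
2 | (4R,5S)-4,5-dihydroxycyclohepta-2,6-dien-1-one (meso cis-diol) | O=C1C=C[C@@H](O)[C@@H](O)C=C1 | intermediate
3 | (3aR,8aS)-2,2-dimethyl-3a,8a-dihydro-6H-cyclohepta[d][1,3]dioxol-6-one (meso) | O=C1C=C[C@H]2OC(C)(C)O[C@H]2C=C1 | intermediate
4 | meso 4,5:7,8-diepoxy-2,2-dimethylhexahydro-6H-cyclohepta[d][1,3]dioxol-6-one, oxirane oxygens anti to the dioxolane | O=C1[C@@H]2O[C@@H]2[C@H]3OC(C)(C)O[C@H]3[C@@H]4O[C@H]14 | intermediate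
5 | methyl 5,6-epoxy-2-hydroxy-3,4-(isopropylidenedioxy)cyclohexane-1-carboxylate (CO2Me, 2-OH and oxirane O on one face, dioxolane oxygens on the other) | COC(=O)[C@@H]1[C@H](O)[C@H]2OC(C)(C)O[C@H]2[C@@H]3O[C@H]13 | intermediate
6 | methyl (3aR,4S,7R,7aS)-4,7-dihydroxy-2,2-dimethyl-3a,4,7,7a-tetrahydro-1,3-benzodioxole-5-carboxylate | CC1(C)O[C@H]2[C@@H](O1)[C@H](O)C=C(C(=O)OC)[C@@H]2O | intermediate
7 | methyl (3aR,4S,7R,7aR)-4-hydroxy-2,2-dimethyl-7-[(triethylsilyl)oxy]-3a,4,7,7a-tetrahydro-1,3-benzodioxole-5-carboxylate | CC1(C)O[C@H]2[C@@H](O1)[C@H](O[Si](CC)(CC)CC)C=C(C(=O)OC)[C@@H]2O | intermediate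
8 | (3aR,4S,7R,7aR)-5-(hydroxymethyl)-2,2-dimethyl-7-[(triethylsilyl)oxy]-3a,4,7,7a-tetrahydro-1,3-benzodioxol-4-ol | CC1(C)O[C@H]2[C@@H](O1)[C@H](O[Si](CC)(CC)CC)C=C(CO)[C@@H]2O | intermediate
9 | [(3aR,4S,7R,7aR)-4-(benzoyloxy)-2,2-dimethyl-7-[(triethylsilyl)oxy]-3a,4,7,7a-tetrahydro-1,3-benzodioxol-5-yl]methyl benzoate | CC1(C)O[C@H]2[C@@H](O1)[C@H](O[Si](CC)(CC)CC)C=C(COC(=O)c3ccccc3)[C@@H]2OC(=O)c2ccccc2 | intermediate
10 | [(3R,4S,5S,6S)-6-(benzoyloxy)-3,4,5-trihydroxycyclohex-1-en-1-yl]methyl benzoate | O[C@H]1[C@@H](O)[C@H](O)C=C(COC(=O)c2ccccc2)[C@@H]1OC(=O)c1ccccc1 | intermediate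
11 | 4,5-O-(1-methoxyethylidene) cyclic orthoacetate of 10 (both epimers at the orthoester carbon) | COC1(C)O[C@H]2[C@@H](O1)[C@H](O)C=C(COC(=O)c3ccccc3)[C@@H]2OC(=O)c2ccccc2 | intermediate
12 | [(3R,4S,5S,6S)-5-(acetyloxy)-6-(benzoyloxy)-3,4-dihydroxycyclohex-1-en-1-yl]methyl benzoate | CC(=O)O[C@H]1[C@@H](O)[C@H](O)C=C(COC(=O)c2ccccc2)[C@@H]1OC(=O)c1ccccc1 | target

**Step count and risks**
Total steps: 9. Longest linear sequence: 9 (fully linear from tropone).

Steps most likely to fail:

Step 4 (the proposed new reaction). Catalyst turnover, the migration itself or the enantioselectivity may be poor, and direct methanolysis of an oxirane can compete. The fallback uses known chemistry; it sets out from 4 and comes back at 6. Sodium methoxide in methanol at 0 °C brings about the same Favorskii-type contraction and E1cB opening without a chiral catalyst, giving the racemate: 6 together with its mirror image methyl (3aS,4R,7S,7aR)-4,7-dihydroxy-2,2-dimethyl-3a,4,7,7a-tetrahydro-1,3-benzodioxole-5-carboxylate F1. Lipase-catalysed kinetic resolution (Amano PS or CAL-B, vinyl acetate, MTBE) acetylates the unhindered 7-OH of one enantiomer, by Kazlauskas' rule the 7R alcohol 6, to methyl (3aR,4S,7R,7aS)-7-(acetyloxy)-4-hydroxy-2,2-dimethyl-3a,4,7,7a-tetrahydro-1,3-benzodioxole-5-carboxylate F2. F2 is separated from unreacted F1 and methanolysed (K2CO3, MeOH, 0 °C) to enantioenriched 6.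

Step 1. Tropone may be attacked at C2=C3, over-oxidised, or the diol may dehydrate to 4-hydroxytropone. The fallback does not set out from 1 but from commercial cyclohept-4-en-1-one F3 and comes back to the route at 3. Upjohn dihydroxylation of the isolated cis-alkene gives (4R,5S)-4,5-dihydroxycycloheptan-1-one F4. 2,2-Dimethoxypropane/PPTS gives the acetonide (3aR,8aS)-2,2-dimethylhexahydro-6H-cyclohepta[d][1,3]dioxol-6-one F5. Double α,β-dehydrogenation on both sides of the ketone with IBX (DMSO–fluorobenzene, 70 °C) gives 3.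

Step 9. The orthoester may open to the 4-O-acetate, or the acetyl may migrate between the cis oxygens. The fallback sets out from 10 and comes back at 12, replacing stereoelectronic control by protecting-group differentiation. TESCl (2.1 equiv)/imidazole at –20 °C silylates the allylic 3-OH and the equatorial 4-OH but not the axial, flanked 5-OH, giving the 3,4-bis-O-triethylsilyl ether of 10 F6. Ac2O/DMAP/pyridine acetylates the remaining 5-OH to give the 5-O-acetyl-3,4-bis-O-triethylsilyl compound F7. HF·pyridine in THF at 0 °C removes both silyl groups to give 12.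

**Further compounds**
F1 | step 4 | methyl (3aS,4R,7S,7aR)-4,7-dihydroxy-2,2-dimethyl-3a,4,7,7a-tetrahydro-1,3-benzodioxole-5-carboxylate (ent-6) | CC1(C)O[C@@H]2[C@H](O1)[C@@H](O)C=C(C(=O)OC)[C@H]2O
F2 | step 4 | methyl (3aR,4S,7R,7aS)-7-(acetyloxy)-4-hydroxy-2,2-dimethyl-3a,4,7,7a-tetrahydro-1,3-benzodioxole-5-carboxylate | CC1(C)O[C@H]2[C@@H](O1)[C@H](OC(C)=O)C=C(C(=O)OC)[C@@H]2O
F3 | step 1 | cyclohept-4-en-1-one | O=C1CCC=CCC1
F4 | step 1 | (4R,5S)-4,5-dihydroxycycloheptan-1-one (meso cis-diol) | O=C1CC[C@@H](O)[C@@H](O)CC1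
F5 | step 1 | (3aR,8aS)-2,2-dimethylhexahydro-6H-cyclohepta[d][1,3]dioxol-6-one (meso) | O=C1CC[C@H]2OC(C)(C)O[C@H]2CC1
F6 | step 9 | 3,4-bis-O-triethylsilyl ether of 10 | O[C@H]1[C@@H](O[Si](CC)(CC)CC)[C@H](O[Si](CC)(CC)CC)C=C(COC(=O)c2ccccc2)[C@@H]1OC(=O)c1ccccc1
F7 | step 9 | 5-O-acetyl-3,4-bis-O-triethylsilyl derivative of 10 | CC(=O)O[C@H]1[C@@H](O[Si](CC)(CC)CC)[C@H](O[Si](CC)(CC)CC)C=C(COC(=O)c2ccccc2)[C@@H]1OC(=O)c1ccccc1
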